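**Plan**

- Retrosynthesis: the two depside C(=O)–O bonds are cut, ring B–ring C first and ring A–ring B second. This leaves 2,3,4-trimethoxy-6-methylbenzoic acid (ring A) and two molecules of benzyl orsellinate (rings B and C, from purchased orsellinic acid).
- Ring A is cut at its C1–C6 bond. Its C1 carboxyl, its oxygens at C2, C3 and C4 and its C6 methyl are those of an orsellinate with one extra oxygen at C3. They map onto an open-chain methyl 3,5,7-trioxooctanoate whose chain C4 already carries the methoxyl.
- That chain is cut at C4–C5 into the dianion of methyl 4-methoxyacetoacetate and a ketal-masked acetoacetyl Weinreb amide.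
- Forward: chain assembly, ketal removal, aldol fold to ring A (the only ring made), O-methylation and saponification. Two rounds of trifluoroacetic anhydride esterification and benzyl ester hydrogenolysis then attach ring B and ring C in turn.
- Stereochemistry: the target has no stereocentre; the sp3 centres of the chain and of the aldol adduct vanish on aromatization.

Key step: step 4

Remark: the open-chain keto esters and the cyclic aldol adduct are written as keto tautomers with undefined sp3 centres; they enolize freely and none of these centres reaches the target.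

**Route**

Step 1
Reactants: 1 ethyl 2-(2-methyl-1,3-dioxolan-2-yl)acetate
Product: 2 N-methoxy-N-methyl-2-(2-methyl-1,3-dioxolan-2-yl)acetamide
Conditions: MeNHOMe·HCl, iPrMgCl, THF, −20 to 0 °C
Reagents that add atoms: N,O-dimethylhydroxylamine hydrochloride, CNOC.Cl
Why: Weinreb amide formation by aminolysis of the ester with the chloromagnesium amide made in the flask is fast at low temperature, and this weakly basic nucleophile leaves the dioxolane and the α-methylene untouched.

Step 2
Reactants: 3 methyl 4-methoxy-3-oxobutanoate (methyl 4-methoxyacetoacetate); 2 N-methoxy-N-methyl-2-(2-methyl-1,3-dioxolan-2-yl)acetamide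
Product: 5 methyl 4-methoxy-6-(2-methyl-1,3-dioxolan-2-yl)-3,5-dioxohexanoate, via dilithium dianion 4 (not isolated)
Conditions: 3 (1.5 equiv), LiN(iPr)2 (2.1 equiv per 3), THF, −78 to 0 °C; then 2 (1 equiv), −78 to 0 °C; AcOH quench
Reagents that add atoms: none
Why: γ-Acylation of a β-keto ester dianion by a Weinreb amide (Weinreb ketone synthesis) forms the chain C4–C5 bond; the chelated tetrahedral adduct persists until work-up, so the new 1,3-diketone never meets excess carbanion, and the dioxolane keeps the distal ketone from enolizing.

Step 3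
Reactants: 5 methyl 4-methoxy-6-(2-methyl-1,3-dioxolan-2-yl)-3,5-dioxohexanoate
Product: 6 methyl 4-methoxy-3,5,7-trioxooctanoate
Conditions: 1 M aq. HCl, THF, 0 °C to rt; crude product used at once
Reagents that add atoms: water, O
Why: Acid-catalysed ketal hydrolysis frees the C7 ketone, and cold dilute acid with short contact should leave the enolized chain open instead of dehydrating it to a pyranone.

Step 4
Reactants: 6 methyl 4-methoxy-3,5,7-trioxooctanoate
Product: 8 methyl 2,4-dihydroxy-3-methoxy-6-methylbenzoate, via cyclic aldol adduct 7 (not isolated)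
Conditions: K2CO3, MeOH, 0 °C to rt; then HCl/MeOH, rt
Reagents that add atoms: none
Why: K2CO3 deprotonates the C2 methylene of the β-keto ester and this enolate adds to the C7 methyl ketone of the same chain to give the cyclic carbinol 7; acidification then drives loss of water and the two enolizations that make ring A aromatic, so that the chain C3 and C5 carbonyls end as the C2 and C4 hydroxyls, the chain C4 methoxyl as the C3 methoxyl and the acetyl terminus as C6 with its methyl. The closest known reaction is the biomimetic intramolecular aldol condensation of 3,5,7-triketo esters to orsellinate (β-resorcylate) esters under carbonate or hydroxide bases. Ring A closes in a 6-(enolendo)-exo-trig aldol mode by forming the arene C1–C6 bond (chain C2–C7). No stereocentre is set, and the sp3 centres of 7 are erased on aromatization. The step needs the aldol mode to win over the Claisen mode (chain C6 onto the ester carbonyl, which would lead to an acylphloroglucinol) and over O-cyclization to pyranones; this is secured by a non-chelating alkali carbonate in methanol with no magnesium template, by the higher electrophilicity of the methyl ketone compared with the ester, and by withholding the acid until the carbon–carbon bond is made. The C4 methoxyl is a spectator whose carbon keeps its hydrogen, so enolization to the arene is not blocked.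

Step 5
Reactants: 8 methyl 2,4-dihydroxy-3-methoxy-6-methylbenzoate
Product: 9 methyl 2,3,4-trimethoxy-6-methylbenzoate
Conditions: MeI (excess), K2CO3, DMF, 50 °C
Reagents that add atoms: iodomethane, CI
Why: Williamson ether synthesis on both phenoxides; excess MeI and gentle heating should also methylate the hydrogen-bonded, flanked C2 hydroxyl.

Step 6
Reactants: 9 methyl 2,3,4-trimethoxy-6-methylbenzoate
Product: 10 2,3,4-trimethoxy-6-methylbenzoic acid
Conditions: KOH, DMSO/H2O, 90 °C; then aq. HCl
Reagents that add atoms: potassium hydroxide, [K+].[OH-]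
Why: Saponification of the di-ortho-substituted benzoate needs hot KOH in aqueous DMSO, conditions under which aryl methyl ethers are inert.

Step 7
Reactants: 11 2,4-dihydroxy-6-methylbenzoic acid (orsellinic acid)
Product: 12 benzyl 2,4-dihydroxy-6-methylbenzoate (benzyl orsellinate)
Conditions: BnBr, KHCO3, DMF, rt
Reagents that add atoms: benzyl bromide, BrCc1ccccc1
Why: Carboxylate O-alkylation (SN2); hydrogencarbonate ionizes only the carboxylic acid, so the phenols stay free, and room temperature avoids decarboxylation.

Step 8
Reactants: 10 2,3,4-trimethoxy-6-methylbenzoic acid; 12 benzyl 2,4-dihydroxy-6-methylbenzoate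
Product: 14 benzyl 2-hydroxy-6-methyl-4-[(2,3,4-trimethoxy-6-methylbenzoyl)oxy]benzoate, via mixed trifluoroacetic anhydride 13 (not isolated)
Conditions: (CF3CO)2O, toluene, 0 °C to rt
Reagents that add atoms: none
Why: Mixed-anhydride esterification: the electron-rich, di-ortho-substituted acid is activated as its trifluoroacetic anhydride (acylium-like) and is captured by the C4 hydroxyl of 12, whose C2 hydroxyl is deactivated by its hydrogen bond to the ester carbonyl.

Step 9
Reactants: 14 benzyl 2-hydroxy-6-methyl-4-[(2,3,4-trimethoxy-6-methylbenzoyl)oxy]benzoate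
Product: 15 2-hydroxy-6-methyl-4-[(2,3,4-trimethoxy-6-methylbenzoyl)oxy]benzoic acid
Conditions: H2 (1 atm), 10% Pd/C, EtOAc, rt
Reagents that add atoms: none
Why: Catalytic hydrogenolysis cleaves only the benzylic C–O bond; the aryl ester and the methyl ethers are stable to it.

Step 10
Reactants: 15 2-hydroxy-6-methyl-4-[(2,3,4-trimethoxy-6-methylbenzoyl)oxy]benzoic acid; 12 benzyl 2,4-dihydroxy-6-methylbenzoate
Product: 17 benzyl 2-hydroxy-4-({2-hydroxy-6-methyl-4-[(2,3,4-trimethoxy-6-methylbenzoyl)oxy]benzoyl}oxy)-6-methylbenzoate, via mixed trifluoroacetic anhydride 16 (not isolated)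
Conditions: (CF3CO)2O, toluene, 0 °C to rt
Reagents that add atoms: none
Why: The same mixed-anhydride esterification joins ring B to the C4 hydroxyl of ring C; the chelated ortho-hydroxyls of both partners are poor nucleophiles, and the acidic medium does not scramble the existing aryl ester.

Step 11
Reactants: 17 benzyl 2-hydroxy-4-({2-hydroxy-6-methyl-4-[(2,3,4-trimethoxy-6-methylbenzoyl)oxy]benzoyl}oxy)-6-methylbenzoate
Product: 18 2-hydroxy-4-({2-hydroxy-6-methyl-4-[(2,3,4-trimethoxy-6-methylbenzoyl)oxy]benzoyl}oxy)-6-methylbenzoic acid (target)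
Conditions: H2 (1 atm), 10% Pd/C, EtOAc, rt
Reagents that add atoms: none
Why: Hydrogenolysis of the benzyl ester under neutral conditions should release the ring C carboxylic acid without touching either depside linkage.

**Compound list**

1 | ethyl 2-(2-methyl-1,3-dioxolan-2-yl)acetate | CCOC(=O)CC1(C)OCCO1 | starting material
2 | N-methoxy-N-methyl-2-(2-methyl-1,3-dioxolan-2-yl)acetamide | CON(C)C(=O)CC1(C)OCCO1 | intermediate
3 | methyl 4-methoxy-3-oxobutanoate | COCC(=O)CC(=O)OC | starting material
4 | dilithium 1,4-dimethoxybuta-1,3-diene-1,3-diolate (dianion of 3, double-bond geometry undefined, not isolated) | [Li+].[Li+].COC=C([O-])C=C([O-])OC | intermediate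
5 | methyl 4-methoxy-6-(2-methyl-1,3-dioxolan-2-yl)-3,5-dioxohexanoate (racemic at C4, enolizable) | COC(=O)CC(=O)C(OC)C(=O)CC1(C)OCCO1 | intermediate
6 | methyl 4-methoxy-3,5,7-trioxooctanoate (racemic at C4, enolizable) | COC(=O)CC(=O)C(OC)C(=O)CC(C)=O | intermediate
7 | methyl 2-hydroxy-5-methoxy-2-methyl-4,6-dioxocyclohexane-1-carboxylate (cyclic aldol adduct, mixture of stereoisomers and enols, not isolated) | COC(=O)C1C(=O)C(OC)C(=O)CC1(C)O | intermediate
8 | methyl 2,4-dihydroxy-3-methoxy-6-methylbenzoate | COC(=O)c1c(C)cc(O)c(OC)c1O | intermediate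
9 | methyl 2,3,4-trimethoxy-6-methylbenzoate | COC(=O)c1c(C)cc(OC)c(OC)c1OC | intermediate
10 | 2,3,4-trimethoxy-6-methylbenzoic acid | COc1cc(C)c(C(=O)O)c(OC)c1OC | intermediate
11 | 2,4-dihydroxy-6-methylbenzoic acid (orsellinic acid) | Cc1cc(O)cc(O)c1C(=O)O | starting material
12 | benzyl 2,4-dihydroxy-6-methylbenzoate | Cc1cc(O)cc(O)c1C(=O)OCc1ccccc1 | intermediate
13 | 2,3,4-trimethoxy-6-methylbenzoic trifluoroacetic anhydride (not isolated) | COc1cc(C)c(C(=O)OC(=O)C(F)(F)F)c(OC)c1OC | intermediate
14 | benzyl 2-hydroxy-6-methyl-4-[(2,3,4-trimethoxy-6-methylbenzoyl)oxy]benzoate | COc1cc(C)c(C(=O)Oc2cc(C)c(C(=O)OCc3ccccc3)c(O)c2)c(OC)c1OC | intermediate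
15 | 2-hydroxy-6-methyl-4-[(2,3,4-trimethoxy-6-methylbenzoyl)oxy]benzoic acid | COc1cc(C)c(C(=O)Oc2cc(C)c(C(=O)O)c(O)c2)c(OC)c1OC | intermediate
16 | 2-hydroxy-6-methyl-4-[(2,3,4-trimethoxy-6-methylbenzoyl)oxy]benzoic trifluoroacetic anhydride (not isolated) | COc1cc(C)c(C(=O)Oc2cc(C)c(C(=O)OC(=O)C(F)(F)F)c(O)c2)c(OC)c1OC | intermediate
17 | benzyl 2-hydroxy-4-({2-hydroxy-6-methyl-4-[(2,3,4-trimethoxy-6-methylbenzoyl)oxy]benzoyl}oxy)-6-methylbenzoate | COc1cc(C)c(C(=O)Oc2cc(C)c(C(=O)Oc3cc(C)c(C(=O)OCc4ccccc4)c(O)c3)c(O)c2)c(OC)c1OC | intermediate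
18 | 2-hydroxy-4-({2-hydroxy-6-methyl-4-[(2,3,4-trimethoxy-6-methylbenzoyl)oxy]benzoyl}oxy)-6-methylbenzoic acid | COc1cc(C)c(C(=O)Oc2cc(C)c(C(=O)Oc3cc(C)c(C(=O)O)c(O)c3)c(O)c2)c(OC)c1OC | target

**Step count**

Total: 11 steps. Longest linear sequence: 10 steps (steps 1, 2, 3, 4, 5, 6, 8, 9, 10, 11, from 1 to 18).

**Steps most likely to fail**

1. Step 4. The chain may close through the wrong atoms: Claisen attack of chain C6 on the ester, O-cyclization to a pyranone, or retro-Claisen fragmentation of the methoxylated 1,3-diketone under the base. The fallback builds ring A's third oxygen on an existing arene instead of folding a chain. It sets out from 12. Rieche formylation (Cl2CHOCH3, TiCl4, CH2Cl2, 0 °C) at C3, between the two hydroxyls, should give benzyl 3-formyl-2,4-dihydroxy-6-methylbenzoate F1; the C5 regioisomer would have to be separated. Dakin oxidation (H2O2, aq. NaOH, 0 °C, under argon) should turn the formyl group into a hydroxyl and give benzyl 2,3,4-trihydroxy-6-methylbenzoate F2. Exhaustive methylation (MeI, K2CO3, DMF) should give benzyl 2,3,4-trimethoxy-6-methylbenzoate F3. Hydrogenolysis (H2, Pd/C, EtOAc) comes back to the route at acid 10.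

2. Step 2. The basic dianion may deprotonate amide 2 at its α-carbon, opening the dioxolane by β-elimination, or the hindered methoxy-bearing carbanion may acylate too slowly. The fallback makes the C4–C5 bond by aldol addition and oxidation instead of acylation. It sets out from 2, which is reduced with LiAlH4 (THF, −40 °C) to 2-(2-methyl-1,3-dioxolan-2-yl)acetaldehyde F4. This aldehyde is added at −78 °C to dianion 4, generated from 3 as in step 2, to give methyl 5-hydroxy-4-methoxy-6-(2-methyl-1,3-dioxolan-2-yl)-3-oxohexanoate F5 as a mixture of diastereomers. Oxidation of the C5 alcohol with Dess–Martin periodinane (CH2Cl2, rt) comes back to the route at 5.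

3. Step 3. Acid may dehydrate the freed triketone to a pyranone during ketal cleavage, or the open chain may decompose on isolation. The fallback makes the pyranone on purpose and uses it as a stable, purifiable store of the chain. It sets out from 5, which CF3CO2H in CH2Cl2 should deketalize and cyclodehydrate to methyl 2-(3-methoxy-6-methyl-4-oxo-4H-pyran-2-yl)acetate F6. Methanolic KOH then opens the pyranone by conjugate addition at its C6 and regenerates the polyanion of 6 in the flask, which closes by the same chain C2-to-C7 aldol via 7. Acidification comes back to the route at 8.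

**Further compounds**

F1 | step 4 | benzyl 3-formyl-2,4-dihydroxy-6-methylbenzoate | Cc1cc(O)c(C=O)c(O)c1C(=O)OCc1ccccc1
F2 | step 4 | benzyl 2,3,4-trihydroxy-6-methylbenzoate | Cc1cc(O)c(O)c(O)c1C(=O)OCc1ccccc1
F3 | step 4 | benzyl 2,3,4-trimethoxy-6-methylbenzoate | COc1cc(C)c(C(=O)OCc2ccccc2)c(OC)c1OC
F4 | step 2 | 2-(2-methyl-1,3-dioxolan-2-yl)acetaldehyde | O=CCC1(C)OCCO1
F5 | step 2 | methyl 5-hydroxy-4-methoxy-6-(2-methyl-1,3-dioxolan-2-yl)-3-oxohexanoate | COC(=O)CC(=O)C(OC)C(O)CC1(C)OCCO1
F6 | step 3 | methyl 2-(3-methoxy-6-methyl-4-oxo-4H-pyran-2-yl)acetate | COC(=O)Cc1oc(C)cc(=O)c1OC
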